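**Plan**

- Retrosynthesis: the two phenols are masked as benzyl ethers and the C3 acetate is traced back to the free (3R,5R)-1,7-diarylheptane-3,5-diol; the chain is then cut at C1–C2 and at C6–C7.
- Enabling feature: the 3,5-diol core is C2-symmetric. C2–C6 is therefore one five-carbon bis-electrophile, (2S,4S)-1,2:4,5-diepoxypentane; the benzylic carbons C1 and C7, each bearing a 4-oxygenated benzene ring, are the same nucleophile; the C3 and C5 hydroxyls are homotopic.
- Forward: pentane-2,4-dione is turned into 1,5-dichloropentane-2,4-dione, hydrogenated to the (2S,4S)-dichlorodiol and closed to the diepoxide. Two 4-(benzyloxy)benzyl Grignard units then open both oxiranes in one operation, joining C1–C2 and C6–C7. No ring of the target is built; both arenes are bought.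
- Stereochemistry: both stereocenters come from the RuCl2[(R)-BINAP]-catalysed hydrogenation of the 1,3-diketone and are not touched afterwards. The change of descriptor from S to R on benzyl opening is a CIP effect only.
- End game: monoacetylation through the cyclic orthoacetate, then hydrogenolysis of both benzyl ethers.

Key step: step 6

Remark on the chemistry: the sense of the hydrogenation is assigned by analogy with pentane-2,4-dione, which RuCl2[(R)-BINAP] reduces to the (R,R)-diol; with CH2Cl in place of CH3 the same spatial outcome carries the descriptors (2S,4S).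

**Route**

Step 1
Reactants: 1 pentane-2,4-dione; 2 chloroacetyl chloride (3 equiv)
Product: 5 copper bis(1,5-dichloropentane-2,4-dionate), Cu(C5H5Cl2O2)2, via 1-chloropentane-2,4-dione 3 (not isolated), via 1,5-dichloropentane-2,4-dione 4 (not isolated)
Conditions: AlCl3 (3 equiv), PhNO2, 60 °C; ice/aq HCl, Et2O extraction; aq Cu(OAc)2, filter the chelate
Reagents that add atoms: copper diacetate, Cu(OAc)2, CC(=O)[O-].CC(=O)[O-].[Cu+2]
Why: Lewis-acid acyl exchange on a 1,3-diketone: the AlCl3-bound diketonate is C-acylated at C3 and sheds acetyl chloride by retro-Claisen cleavage, twice, the volatile acetyl chloride driving the exchange; the diketone is then taken out of the ether extract as its sparingly soluble divalent-copper chelate, which frees it from nitrobenzene and tar.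

Step 2
Reactants: 5 copper bis(1,5-dichloropentane-2,4-dionate)
Product: 4 1,5-dichloropentane-2,4-dione
Conditions: 10% aq H2SO4, Et2O, rt; bulb-to-bulb distillation, use at once
Reagents that add atoms: none
Why: Protonolysis of a metal β-diketonate: dilute sulfuric acid carries the copper into water as CuSO4 and the neutral diketone partitions into ether; it is used immediately because α-chloro-β-diketones darken on storage.

Step 3
Reactants: 4 1,5-dichloropentane-2,4-dione
Product: 7 (2S,4S)-1,5-dichloropentane-2,4-diol, via (4S)-1,5-dichloro-4-hydroxypentan-2-one 6 (not isolated)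
Conditions: H2 (ca. 85 bar), RuCl2[(R)-BINAP] (ca. 0.2 mol%, as Ru2Cl4[(R)-BINAP]2·NEt3), MeOH, 80–100 °C, short reaction time; recrystallise
Reagents that add atoms: none
Why: Noyori asymmetric hydrogenation of a 1,3-diketone: the chelated substrate is reduced twice under catalyst control, the (R)-BINAP ligand setting the first carbinol (in 6) and then the second with the same facial sense, so both new stereocenters should be S and anti to each other; hot, fast conditions are chosen as for 4-chloroacetoacetates, and crystallisation should remove any meso isomer.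

Step 4
Reactants: 7 (2S,4S)-1,5-dichloropentane-2,4-diol
Product: 9 (2S,4S)-1,2:4,5-diepoxypentane [(2S,2'S)-2,2'-methylenebis(oxirane)], via chlorohydrin monoepoxide 8 (not isolated)
Conditions: KOH (powdered, 3 equiv), Et2O, rt; careful distillation
Reagents that add atoms: none
Why: Twofold intramolecular Williamson etherification (3-exo-tet SN2 of each alkoxide on its primary C–Cl bond); the carbinol C–O bonds are not broken, so both stereocenters are retained as (2S,4S).

Step 5
Reactants: 10 4-(benzyloxy)benzyl chloride
Product: 11 4-(benzyloxy)benzylmagnesium chloride (THF solution, titrated)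
Conditions: Mg turnings (3 equiv, dry-stirred under Ar), THF, 0 °C, slow addition to ca. 0.25 M
Reagents that add atoms: magnesium, [Mg]
Why: Grignard formation by magnesium insertion into a benzylic C–Cl bond; slow addition at high dilution over excess activated metal keeps the stationary halide concentration low and so should suppress Wurtz homocoupling, and the aryl benzyl ether is inert.

Step 6
Reactants: 9 (2S,4S)-1,2:4,5-diepoxypentane; 11 4-(benzyloxy)benzylmagnesium chloride (2.6 equiv)
Product: 14 (3R,5R)-1,7-bis[4-(benzyloxy)phenyl]heptane-3,5-diol, via mono-opened epoxy alkoxide 12 (not isolated), via bis(chloromagnesium) diolate 13 (not isolated)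
Conditions: CuI (10 mol%), THF, −40 → 0 °C; then 1 M aq HCl, 0 °C
Reagents that add atoms: none
Why: Transmetalation of 11 to monovalent copper gives a benzylcuprate that attacks the unsubstituted CH2 carbon of an oxirane in an SN2-type oxidative addition, and reductive elimination from the trivalent-copper alkyl forms C1–C2 and then C6–C7, releasing the chloromagnesium alkoxides 12 and 13 in turn. The closest known reaction type is the copper-catalysed Grignard opening of terminal epoxides, run here in both directions on one C5 diepoxide as is common practice for this bis-electrophile with vinyl and alkyl Grignard reagents. No ring closes in this step; both oxiranes open and the acyclic C7 chain is complete. No stereocenter is created: the C–O bonds at C3 and C5 are never broken, so the configuration of 9 passes unchanged into 14, and the descriptor changes from S to R only because the new CH2CH2Ar arm ranks below the central CH2. The step needs regioselectivity only (terminal CH2 against internal CH of the oxirane, benzylic carbon against ring ortho carbon of the nucleophile, carbon against chloride as the attacking atom, double against single opening); the unhindered termini, the soft copper-bound benzyl group, the chloride counter-ion, the low temperature and the excess of 11 should secure it.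

Step 7
Reactants: 14 (3R,5R)-1,7-bis[4-(benzyloxy)phenyl]heptane-3,5-diol
Product: 16 (3R,5R)-1,7-bis[4-(benzyloxy)phenyl]-5-hydroxyheptan-3-yl acetate, via cyclic orthoacetate 15 (not isolated)
Conditions: MeC(OMe)3 (1.5 equiv), PPTS (5 mol%), CH2Cl2, rt; then H2O, rt
Reagents that add atoms: trimethyl orthoacetate, CC(OC)(OC)OC; water, O
Why: Monoacylation of a diol through its cyclic orthoester: acid-catalysed exchange of two methoxy groups closes the 2-methoxy-2-methyl-1,3-dioxane 15, and water opens the derived dioxan-2-ylium ion at the orthoester carbon to exactly one acetate and one hydroxyl; because the two hydroxyls of 14 are homotopic, either mode of opening gives the same (3R,5R) monoacetate and no carbinol C–O bond is broken.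

Step 8
Reactants: 16 (3R,5R)-1,7-bis[4-(benzyloxy)phenyl]-5-hydroxyheptan-3-yl acetate
Product: 19 (3R,5R)-5-hydroxy-1,7-bis(4-hydroxyphenyl)heptan-3-yl acetate, via C7-aryl monobenzyl ether 17 (not isolated), via C1-aryl monobenzyl ether 18 (not isolated)
Conditions: H2 (1 atm), 10% Pd/C, EtOAc, rt
Reagents that add atoms: none
Why: Catalytic hydrogenolysis of aryl benzyl ethers over Pd/C; the secondary acetate and the non-benzylic carbinol are inert in neutral ethyl acetate, and any 1,3-acetyl shift between O3 and O5 would be degenerate.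

**Compound list**

1 | pentane-2,4-dione | CC(=O)CC(C)=O | starting material
2 | chloroacetyl chloride | ClCC(Cl)=O | starting material
3 | 1-chloropentane-2,4-dione | ClCC(=O)CC(C)=O | intermediate (not isolated)
4 | 1,5-dichloropentane-2,4-dione | ClCC(=O)CC(=O)CCl | intermediate
5 | copper bis(1,5-dichloropentane-2,4-dionate), Cu(C5H5Cl2O2)2 | [Cu+2].[O-]C(CCl)=CC(=O)CCl.[O-]C(CCl)=CC(=O)CCl | intermediate
6 | (4S)-1,5-dichloro-4-hydroxypentan-2-one | ClCC(=O)C[C@H](O)CCl | intermediate (not isolated)
7 | (2S,4S)-1,5-dichloropentane-2,4-diol | ClC[C@@H](O)C[C@H](O)CCl | intermediate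
8 | (2S)-1-chloro-3-[(2S)-oxiran-2-yl]propan-2-ol | ClC[C@@H](O)C[C@H]1CO1 | intermediate (not isolated)
9 | (2S,4S)-1,2:4,5-diepoxypentane [(2S,2'S)-2,2'-methylenebis(oxirane)] | C1O[C@H]1C[C@H]1CO1 | intermediate
10 | 4-(benzyloxy)benzyl chloride [1-(benzyloxy)-4-(chloromethyl)benzene] | ClCc1ccc(OCc2ccccc2)cc1 | starting material
11 | 4-(benzyloxy)benzylmagnesium chloride | Cl[Mg]Cc1ccc(OCc2ccccc2)cc1 | intermediate
12 | chloromagnesium (2R)-4-[4-(benzyloxy)phenyl]-1-[(2S)-oxiran-2-yl]butan-2-olate | Cl[Mg]O[C@H](CCc1ccc(OCc2ccccc2)cc1)C[C@H]1CO1 | intermediate (not isolated)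
13 | bis(chloromagnesium) (3R,5R)-1,7-bis[4-(benzyloxy)phenyl]heptane-3,5-diolate | Cl[Mg]O[C@H](CCc1ccc(OCc2ccccc2)cc1)C[C@H](O[Mg]Cl)CCc1ccc(OCc2ccccc2)cc1 | intermediate (not isolated)
14 | (3R,5R)-1,7-bis[4-(benzyloxy)phenyl]heptane-3,5-diol | O[C@H](CCc1ccc(OCc2ccccc2)cc1)C[C@H](O)CCc1ccc(OCc2ccccc2)cc1 | intermediate
15 | (4R,6R)-4,6-bis{2-[4-(benzyloxy)phenyl]ethyl}-2-methoxy-2-methyl-1,3-dioxane | COC1(C)O[C@H](CCc2ccc(OCc3ccccc3)cc2)C[C@@H](CCc2ccc(OCc3ccccc3)cc2)O1 | intermediate (not isolated)
16 | (3R,5R)-1,7-bis[4-(benzyloxy)phenyl]-5-hydroxyheptan-3-yl acetate | CC(=O)O[C@H](CCc1ccc(OCc2ccccc2)cc1)C[C@H](O)CCc1ccc(OCc2ccccc2)cc1 | intermediate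
17 | (3R,5R)-7-[4-(benzyloxy)phenyl]-5-hydroxy-1-(4-hydroxyphenyl)heptan-3-yl acetate | CC(=O)O[C@H](CCc1ccc(O)cc1)C[C@H](O)CCc1ccc(OCc2ccccc2)cc1 | intermediate (not isolated)
18 | (3R,5R)-1-[4-(benzyloxy)phenyl]-5-hydroxy-7-(4-hydroxyphenyl)heptan-3-yl acetate | CC(=O)O[C@H](CCc1ccc(OCc2ccccc2)cc1)C[C@H](O)CCc1ccc(O)cc1 | intermediate (not isolated)
19 | (3R,5R)-5-hydroxy-1,7-bis(4-hydroxyphenyl)heptan-3-yl acetate | CC(=O)O[C@H](CCc1ccc(O)cc1)C[C@H](O)CCc1ccc(O)cc1 | target

**Summary**

Total step count: 8. Longest linear sequence: 7 (steps 1–4 and 6–8); step 5 is a one-step side branch.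

Steps most likely to fail:

1. Step 6. The oxiranes may be opened by chloride delivered through the Schlenk equilibrium, the sequence may stall after the first opening, or the benzylic reagent may attack through its ring ortho carbon. Fallback, setting out from 9: purchased 4-(benzyloxy)benzaldehyde is condensed with propane-1,3-dithiol (BF3·OEt2, CH2Cl2) to 2-[4-(benzyloxy)phenyl]-1,3-dithiane F1. Deprotonation with n-BuLi (THF, −30 °C) gives 2-lithio-2-[4-(benzyloxy)phenyl]-1,3-dithiane F2, a halide-free, non-ambident carbanion. Two equivalents open both CH2 termini of 9 to give (2S,4S)-1,5-bis{2-[4-(benzyloxy)phenyl]-1,3-dithian-2-yl}pentane-2,4-diol F3 after aqueous quench. Desulfurisation with nickel boride (NiCl2·6H2O, NaBH4, MeOH–THF), which should spare the aryl benzyl ethers, comes back to the route at 14.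

2. Step 5. Wurtz homocoupling of the electron-rich benzylic chloride during magnesium insertion may leave a low titre. Fallback, setting out from 10: displacement with PhSO2Na (DMF, rt) gives 4-(benzyloxy)benzyl phenyl sulfone F4, whose benzylic carbanion is made by C–H deprotonation and not by metal insertion. n-BuLi (THF–DMPU, −78 °C) gives lithio-[4-(benzyloxy)phenyl](phenylsulfonyl)methane F5, which opens both oxiranes of 9 on warming to give (3S,5S)-1,7-bis[4-(benzyloxy)phenyl]-1,7-bis(phenylsulfonyl)heptane-3,5-diol F6 (epimers at C1 and C7) after aqueous quench. Reductive desulfonylation with Na(Hg)/Na2HPO4 in MeOH–THF at −20 °C comes back to the route at 14.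

3. Step 7. Ring closure to the six-membered orthoester of the anti-diol may be incomplete, acyclic mixed orthoesters forming in its place, so that hydrolysis would deliver diol, monoacetate and diacetate together. Fallback, setting out from 14: heating with Bu2SnO in toluene with azeotropic removal of water gives (4R,6R)-4,6-bis{2-[4-(benzyloxy)phenyl]ethyl}-2,2-dibutyl-1,3,2-dioxastanninane F7. AcCl (1.0 equiv, CH2Cl2, 0 °C) acylates one tin-bound oxygen only, giving (3R,5R)-1,7-bis[4-(benzyloxy)phenyl]-5-{[dibutyl(chloro)stannyl]oxy}heptan-3-yl acetate F8. Aqueous work-up cleaves the remaining O–Sn bond and comes back to the route at 16.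

Further compounds
F1 | step 6 | 2-[4-(benzyloxy)phenyl]-1,3-dithiane | C1CSC(SC1)c1ccc(OCc2ccccc2)cc1
F2 | step 6 | 2-lithio-2-[4-(benzyloxy)phenyl]-1,3-dithiane | [Li]C1(SCCCS1)c1ccc(OCc2ccccc2)cc1
F3 | step 6 | (2S,4S)-1,5-bis{2-[4-(benzyloxy)phenyl]-1,3-dithian-2-yl}pentane-2,4-diol | O[C@H](CC1(SCCCS1)c1ccc(OCc2ccccc2)cc1)C[C@H](O)CC1(SCCCS1)c1ccc(OCc2ccccc2)cc1
F4 | step 5 | 4-(benzyloxy)benzyl phenyl sulfone | O=S(=O)(Cc1ccc(OCc2ccccc2)cc1)c1ccccc1
F5 | step 5 | lithio-[4-(benzyloxy)phenyl](phenylsulfonyl)methane | [Li]C(c1ccc(OCc2ccccc2)cc1)S(=O)(=O)c1ccccc1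
F6 | step 5 | (3S,5S)-1,7-bis[4-(benzyloxy)phenyl]-1,7-bis(phenylsulfonyl)heptane-3,5-diol | O[C@H](CC(c1ccc(OCc2ccccc2)cc1)S(=O)(=O)c1ccccc1)C[C@H](O)CC(c1ccc(OCc2ccccc2)cc1)S(=O)(=O)c1ccccc1
F7 | step 7 | (4R,6R)-4,6-bis{2-[4-(benzyloxy)phenyl]ethyl}-2,2-dibutyl-1,3,2-dioxastanninane | CCCC[Sn]1(CCCC)O[C@H](CCc2ccc(OCc3ccccc3)cc2)C[C@@H](CCc2ccc(OCc3ccccc3)cc2)O1
F8 | step 7 | (3R,5R)-1,7-bis[4-(benzyloxy)phenyl]-5-{[dibutyl(chloro)stannyl]oxy}heptan-3-yl acetate | CC(=O)O[C@H](CCc1ccc(OCc2ccccc2)cc1)C[C@H](O[Sn](Cl)(CCCC)CCCC)CCc1ccc(OCc2ccccc2)cc1
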